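All runs are simulated on assumed constants; scatter was added.

- Build each flask one process at a time, and carry two numbers from zeta to the others.

| flask | Z | D | X | remark | time |
|---|---|---|---|---|---|
| beta | 0.071 M | 8.2 mM | 3.5 mM | run made earlier |  |
| zeta | 0.071 M | 27 mM | 3.5 mM | run made earlier |  |
| epsilon | 0.071 M | 7.1 mM | 6.9 mM | run made earlier |  |
| spring | 0.071 M | 15.0 mM | 2.5 mM |  | 4.0 min |
| summer | 0.071 M | 15.0 mM | 2.0 mM |  | 4.0 min |
| dawn | 0.071 M | 20.0 mM | 15 mM |  | 4.0 min |
| midnight | 0.15 M | 7.10 mM | 10 mM |  | 4.0 min |
| winter | 0.071 M | 7.10 mM | 3.5 mM |  | 4.0 min |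

| run | time / min | E / % | Z / % |
|---|---|---|---|
| beta | 0.667 | 16.0 | 85.1 |
| beta | 1.33 | 24.5 | 74.8 |
| beta | 2.00 | 33.0 | 66.0 |
| beta | 3.00 | 42.4 | 59.4 |
| zeta | 0.250 | 6.5 | 93.1 |
| zeta | 0.500 | 11.7 | 89.5 |
| zeta | 1.33 | 21.0 | 79.7 |
| zeta | 3.00 | 25.5 | 73.5 |
| epsilon | 0.250 | 12.5 | 85.5 |
| epsilon | 0.500 | 22.9 | 75.4 |
| epsilon | 1.33 | 45.0 | 55.1 |
| epsilon | 3.00 | 67.8 | 33.0 |

(standard deviation of a reading: 1 percentage point)

* all flasks from highest to lowest amount of E, in percent of the Z charged, at 4.0 min (spring / summer / dawn / midnight / winter)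
* the same order at 25 s (spring / summer / dawn / midnight / winter)
* the amount of E, in percent of the Z charged of the flask you put first, at 4.0 min
* the amount of E, in percent of the Z charged of the flask you put last, at 4.0 min

- reactions considered so far: Z + X -> Q + E; Z + Q -> E + Q; Q + D -> J; X -> L; X -> G

- First layer: let Q live for ever in Z + Q -> E + Q. Then ln(charged [Z]/[Z]) grows with time in proportion to [Q], and [Q] comes from [X]. The readings show this: epsilon has twice the X of beta and, at 3.00 min, 2.13 times its logarithm. This layer has no stop.
- Second layer: add Q + D -> J. While [D] stands near its charge, the loss of Q is pseudo-first-order, with a life proportional to 1/[D], so the logarithm climbs to a limit. Call that limit the reach: a constant times [X]/[D].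
- Zeta gives both numbers. Taking its last reading as the stall, the constant is 2.38. The share of that stall reached at 1.33 min gives a life of 0.996 min at 27 mM of D.
- So the logarithm at time t is the reach times (1 − exp(−t/life)). The crossing is the life: well before it [X] ranks the flasks, and well after it [X]/[D] does.
- Dawn's life is 1.34 min, longer than 25 s, so there dawn leads on its larger [X]: you get 37.8 % against midnight's 29.4 %.
- At 4.0 min midnight's reach of 3.35 exceeds dawn's 1.78, which gives midnight 88.7 % and dawn 81.6 %.
- Summer has a reach of 0.317, so its ceiling is 27.2 % and its value at 4.0 min is 24.6 %, the lowest on this reckoning.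
- Third layer: X also leaves by way of L and G, and the constant from zeta already carries that loss at this [Z]. Q also uses up D. Dawn charges 0.750 X per D against zeta's 0.130, so [D] sinks there, and you should treat dawn's figure as low.
- The forecast gives midnight > dawn > winter > spring > summer at 4.0 min and dawn > midnight > winter > spring > summer at 25 s, with 87 % on top and 24 % at the bottom, and it notes that “More D makes the conversion stall sooner”.
- The flasks give midnight > dawn > winter > spring > summer at 4.0 min and dawn > midnight > winter > spring > summer at 25 s, with 88.4 % and 23.3 % at the two ends.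

    Z + X → Q + E (k = 1.70 /M/s)
    Z + Q → E + Q, rate k2*[Q]*[Z] (k = 1.30 /M/s)
    Q + D → J (k = 0.600 /M/s)
    X → L (k = 2.60 × 10⁻⁶ /s)
    X → G (k = 0.0110 /s)

- Summer stands at 23.3 % mainly because its X falls to 0 %: with X held at its charge, E would stand at 96.9 %. At ten times the time, summer stands at 26.5 %, and its reach gave 27.2 %. In the neighbour of midnight with 0.028 M of D, the same rule gives 56.6 %, and that flask stands at 60.1 %.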